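The target is luteolin (rings A, C and B) that carries a 3-hydroxy-γ-cyclogeranyl ring at C6 of ring A through C7'H2. The plan rests on that carbocycle (C1' = ring CH, C2' = C(=CH2), C3' = CHOH, C6' = CMe2), a folded 4-oxygenated geranyl chain whose C1'–C6' bond is the biosynthetic one.
Last disconnection: pyranone ring C is opened at O1–C2 to an o-hydroxyaryl ynone. The ynone comes from a ring A salicylaldehyde and silylated 3,4-dihydroxyphenylacetylene (ring B).
Key disconnection: C1'–C6' is cut to a C6' tertiary alcohol and an E-allylsilane (Me3SiCH2 on C2'). Rings A and B are bought, the carbocycle is formed first and ring C last.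
C7'–C1' is cut to a benzylic zinc reagent (from 2,4,6-trihydroxybenzaldehyde, para oxygen marked as pivalate) and an (E)-iodoalkene. The iodoalkene is made by chelate-controlled anti-carbomagnesiation of an (S)-propargylic alcohol with Me3SiCH2MgCl.
C3' is set by asymmetric transfer hydrogenation of an ynone built from ethyl levulinate and ethynyltrimethylsilane, and C3' then controls C1' in the ring closure.

Key step: step 12

Remark: TBS = tert-butyldimethylsilyl, TBSO = its oxy form, Piv = pivaloyl; primed locants belong to the terpenoid unit and unprimed ones to the flavone. It is assumed that the usual sense of induction of the (S,S)-TsDPEN ruthenium catalyst on alkynyl ketones (S carbinol) holds for the ynone used here.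

Step 1
Reactants: 1 ethyl levulinate (ethyl 4-oxopentanoate)
Product: 3 5,5-dimethyldihydrofuran-2(3H)-one, via open-chain bromomagnesium alkoxide 2 (not isolated)
Conditions: MeMgBr (1.05 equiv), THF, −40 → 0 °C; aq NH4Cl
Reagents that add atoms: methylmagnesium bromide, C[Mg]Br
Why: Chemoselective Grignard addition to the ketone, which is far more electrophilic than the ester at low temperature, is followed by lactonisation of the tertiary alkoxide on to the ester, which installs the future C6' gem-dimethyl carbinol carbon.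

Step 2
Reactants: 3 5,5-dimethyldihydrofuran-2(3H)-one; 4 ethynyltrimethylsilane
Product: 6 6-hydroxy-6-methyl-1-(trimethylsilyl)hept-1-yn-3-one, via lithium (trimethylsilyl)acetylide 5 (not isolated)
Conditions: 4 (1.15 equiv), n-BuLi (1.1 equiv), THF, −78 °C; then 3, −78 °C; aq NH4Cl at −78 °C
Reagents that add atoms: none
Why: Acylation of a lithium acetylide by a lactone stops after one addition because the adduct does not collapse to the ketone before the cold quench, and ring opening frees the tertiary alcohol that later serves as the cation source, so no protecting group is needed there.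

Step 3
Reactants: 6 6-hydroxy-6-methyl-1-(trimethylsilyl)hept-1-yn-3-one
Product: 7 (S)-6-methyl-1-(trimethylsilyl)hept-1-yne-3,6-diol
Conditions: Ru[(S,S)-TsDPEN](p-cymene) (1 mol%, 16-electron amido complex), i-PrOH, rt
Reagents that add atoms: none
Why: In this Noyori asymmetric transfer hydrogenation of an alkynyl ketone the chiral ruthenium hydride distinguishes the alkynyl from the alkyl flank and should deliver hydride to the face that gives the S carbinol (C3'), while the tertiary alcohol and the C–Si bond stay inert under these base-free conditions.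

Step 4
Reactants: 7 (S)-6-methyl-1-(trimethylsilyl)hept-1-yne-3,6-diol
Product: 8 (S)-6-methylhept-1-yne-3,6-diol
Conditions: K2CO3 (0.2 equiv), MeOH, rt
Reagents that add atoms: none
Why: Base-catalysed methanolysis of the alkynyl C–Si bond (protiodesilylation) exposes the terminal alkyne and touches neither carbinol.

Step 5
Reactants: 8 (S)-6-methylhept-1-yne-3,6-diol; 9 (trimethylsilyl)methylmagnesium chloride
Product: 11 (1E,3S)-1-iodo-6-methyl-2-[(trimethylsilyl)methyl]hept-1-ene-3,6-diol, via chelated alkenylmagnesium chloride 10 (not isolated)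
Conditions: 9 (5 equiv), CuI (0.3 equiv), Et2O–toluene, −20 °C → rt; then I2 in THF added at −40 °C to the first lasting colour; aq Na2S2O3
Reagents that add atoms: iodine, II
Why: Copper-catalysed anti-carbomagnesiation of a secondary terminal propargylic alkoxide delivers Me3SiCH2 to the proximal carbon C2' and leaves magnesium on C1' held cis to C3' by the alkoxide chelate, so iodinolysis with retention places iodine cis to C3' (E isomer) with regiochemistry and geometry fixed by the chelate and C3' untouched.

Step 6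
Reactants: 11 (1E,3S)-1-iodo-6-methyl-2-[(trimethylsilyl)methyl]hept-1-ene-3,6-diol
Product: 12 (5S,6E)-5-(TBSO)-7-iodo-2-methyl-6-[(trimethylsilyl)methyl]hept-6-en-2-ol
Conditions: TBSCl (1.2 equiv), imidazole (2.5 equiv), DMF, 0 °C → rt
Reagents that add atoms: tert-butyldimethylsilyl chloride, CC(C)(C)[Si](C)(C)Cl
Why: Silyl ether formation with TBSCl and imidazole is strongly sensitive to hindrance, so the secondary allylic hydroxyl reacts and the tertiary hydroxyl stays free.

Step 7
Reactants: 13 2,4,6-trihydroxybenzaldehyde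
Product: 14 4-formyl-3,5-dihydroxyphenyl pivalate
Conditions: PivCl (1.0 equiv), Et3N (1.05 equiv), THF, −20 → 0 °C
Reagents that add atoms: pivaloyl chloride, CC(C)(C)C(=O)Cl
Why: In this regioselective O-acylation one equivalent of amine base generates only the most acidic para phenoxide, while the two ortho hydroxyls are hydrogen-bonded to and flanked by the formyl group and are shielded from the bulky acyl chloride, so the oxygen that will become O1 is marked.

Step 8
Reactants: 14 4-formyl-3,5-dihydroxyphenyl pivalate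
Product: 15 3,5-bis(TBSO)-4-formylphenyl pivalate
Conditions: TBSOTf (2.4 equiv), 2,6-lutidine (3 equiv), CH2Cl2, 0 °C
Reagents that add atoms: tert-butyldimethylsilyl triflate, CC(C)(C)[Si](C)(C)OS(=O)(=O)C(F)(F)F
Why: Silylation with the silyl triflate overcomes the hydrogen bonding of the ortho phenols, and the non-nucleophilic base leaves the aryl pivalate alone.

Step 9
Reactants: 15 3,5-bis(TBSO)-4-formylphenyl pivalate
Product: 16 3,5-bis(TBSO)-4-(hydroxymethyl)phenyl pivalate
Conditions: NaBH4, THF–EtOH, 0 °C, short contact; aq NH4Cl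
Reagents that add atoms: none
Why: Borohydride reduction of the aldehyde is much faster than attack on the hindered aryl ester, and the cold, quickly quenched medium gives the ortho silyl groups no time to migrate to the new alkoxide.

Step 10
Reactants: 16 3,5-bis(TBSO)-4-(hydroxymethyl)phenyl pivalate
Product: 17 3,5-bis(TBSO)-4-(chloromethyl)phenyl pivalate
Conditions: MsCl (1.2 equiv), Et3N (1.5 equiv), CH2Cl2, 0 °C → rt; used without chromatography
Reagents that add atoms: methanesulfonyl chloride (chloride source), CS(=O)(=O)Cl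
Why: Mesylation of an electron-rich benzylic alcohol is followed in the flask by nucleophilic substitution of the labile mesylate by the chloride released, which gives the benzylic chloride without free acid.

Step 11
Reactants: 17 3,5-bis(TBSO)-4-(chloromethyl)phenyl pivalate; 12 (5S,6E)-5-(TBSO)-7-iodo-2-methyl-6-[(trimethylsilyl)methyl]hept-6-en-2-ol
Product: 19 4-[(2E,4S)-4-(TBSO)-7-hydroxy-7-methyl-3-(trimethylsilylmethyl)oct-2-en-1-yl]-3,5-bis(TBSO)phenyl pivalate (cyclisation precursor), via benzylic zinc chloride 18 (not isolated)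
Conditions: 17 (1.5 equiv), Zn dust, LiCl, THF, 25 °C; then 12, Pd(OAc)2 (2 mol%), SPhos (4 mol%), THF, 25 °C
Reagents that add atoms: none
Why: LiCl-assisted zinc insertion into the benzylic chloride and Negishi sp3–sp2 cross-coupling form C7'–C1' with retention of the alkene geometry, and the mild organozinc tolerates the pivalate, the silyl ethers, the allylsilane and the free tertiary alcohol, which a Grignard-based coupling would not.

Step 12
Reactants: 19 4-[(2E,4S)-4-(TBSO)-7-hydroxy-7-methyl-3-(trimethylsilylmethyl)oct-2-en-1-yl]-3,5-bis(TBSO)phenyl pivalate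
Product: 20 4-{[(1S,3S)-3-(TBSO)-6,6-dimethyl-2-methylidenecyclohexyl]methyl}-3,5-bis(TBSO)phenyl pivalate
Conditions: SnCl4 (2.0 equiv), 2,6-di-tert-butyl-4-methylpyridine (1.5 equiv), CH2Cl2 (0.01 M), −78 → −40 °C; Et3N, then aq NaHCO3
Reagents that add atoms: none
Why: SnCl4 binds the C6' hydroxyl and ionises the C6'–O bond to the tertiary cation, the γ-carbon C1' of the allylsilane attacks it anti to the C–Si bond, and the β-silyl-stabilised cation at C2' sheds Me3Si, so the only alkene that can arise is the exocyclic C2'=CH2. The closest known chemistry is the allylsilane-terminated cation–olefin cyclisation of the γ-cyclogeranyl series, which is the intramolecular form of the Lewis-acid tert-alkylation of allylsilanes (Hosomi–Sakurai type). The carbocycle closes in the 6-endo-trig mode with respect to C1'=C2' through a chair-like transition state. C1' is controlled by C3': ArCH2 is cis to C3' on the E-alkene and must become axial in either chair, so the chair with OTBS equatorial (C3'–H turned towards ArCH2, no syn-diaxial ArCH2/OTBS contact, least allylic 1,3-strain) should be followed and give the trans (1'S,3'S) ring. The step needs ionisation at C6' and not at the allylic C3'–O bond, capture by carbon and not by oxygen, and no protodesilylation. These are secured by the tertiary versus secondary character of the two C–O bonds at low temperature, by the bulky silyl and acyl caps on the C3' and aryl oxygens (a silyloxonium formed at the C3' oxygen can revert, whereas C–C closure with loss of silicon cannot), and by the hindered pyridine that takes up HCl.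

Step 13
Reactants: 20 4-{[(1S,3S)-3-(TBSO)-6,6-dimethyl-2-methylidenecyclohexyl]methyl}-3,5-bis(TBSO)phenyl pivalate
Product: 21 4-{[(1S,3S)-3-(TBSO)-6,6-dimethyl-2-methylidenecyclohexyl]methyl}-3,5-bis(TBSO)phenol
Conditions: i-Bu2AlH (2.5 equiv), CH2Cl2, −78 °C; aq potassium sodium tartrate
Reagents that add atoms: none
Why: Reductive cleavage of the aryl pivalate by the aluminium hydride needs neither base nor fluoride, so all three silyl ethers persist, and at −78 °C the exocyclic alkene is not hydroaluminated.

Step 14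
Reactants: 21 4-{[(1S,3S)-3-(TBSO)-6,6-dimethyl-2-methylidenecyclohexyl]methyl}-3,5-bis(TBSO)phenol
Product: 22 3-{[(1S,3S)-3-(TBSO)-6,6-dimethyl-2-methylidenecyclohexyl]methyl}-2,4-bis(TBSO)-6-hydroxybenzaldehyde
Conditions: MgCl2 (3 equiv), Et3N (6 equiv), (CH2O)n (10 equiv), THF, 65 °C; aq citric acid
Reagents that add atoms: paraformaldehyde (as formaldehyde), C=O
Why: In the Casnati–Skattebøl ortho-formylation the magnesium phenoxide delivers formaldehyde only to a carbon ortho to the free oxygen and a second formaldehyde accepts hydride, and since both ortho positions lead to the same constitution a single aldehyde (the future C4 on C4a) should result under non-acidic conditions that spare the alkene.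

Step 15
Reactants: 23 3,4-dihydroxybenzaldehyde
Product: 24 3,4-bis(TBSO)benzaldehyde
Conditions: TBSCl (2.4 equiv), imidazole (5 equiv), DMF, rt
Reagents that add atoms: tert-butyldimethylsilyl chloride, CC(C)(C)[Si](C)(C)Cl
Why: Standard silylation of both catechol hydroxyls gives ring B the same fluoride-labile protection as the rest of the molecule.

Step 16
Reactants: 24 3,4-bis(TBSO)benzaldehyde
Product: 25 4-ethynyl-1,2-bis(TBSO)benzene
Conditions: Me3SiCHN2 (1.2 equiv), n-BuLi (1.2 equiv), THF, −78 °C; then 24, −78 °C → rt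
Reagents that add atoms: (trimethylsilyl)diazomethane, C[Si](C)(C)C=[N+]=[N-]
Why: The Colvin rearrangement (addition of the lithiated silyldiazomethane, Peterson-type loss of silanolate, loss of N2 and 1,2-shift of the alkylidene carbene) homologates the aryl aldehyde to the terminal alkyne without the carbonate and methanol medium that would strip aryl silyl ethers.

Step 17
Reactants: 22 3-{[(1S,3S)-3-(TBSO)-6,6-dimethyl-2-methylidenecyclohexyl]methyl}-2,4-bis(TBSO)-6-hydroxybenzaldehyde; 25 4-ethynyl-1,2-bis(TBSO)benzene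
Product: 27 1-(ring A aryl)-3-[3,4-bis(TBSO)phenyl]prop-2-yn-1-ol (both carbinol epimers; ring A aryl = 2,4-bis(TBSO)-6-hydroxy-3-{[(1S,3S)-3-(TBSO)-6,6-dimethyl-2-methylidenecyclohexyl]methyl}phenyl), via alkynylmagnesium bromide 26 (not isolated)
Conditions: 25 (3.0 equiv), EtMgBr (2.9 equiv), THF, 0 → 40 °C; then 22, 0 °C → rt; aq NH4Cl
Reagents that add atoms: none
Why: In this 1,2-addition of an alkynyl Grignard reagent to a salicylaldehyde the first equivalent forms the magnesium phenoxide, whose chelation activates the carbonyl for the slim nucleophile, magnesium alkoxides are reluctant to trigger silyl migration, and the new carbinol centre is removed in the next step.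

Step 18
Reactants: 27 1-(ring A aryl)-3-[3,4-bis(TBSO)phenyl]prop-2-yn-1-ol
Product: 28 1-(ring A aryl)-3-[3,4-bis(TBSO)phenyl]prop-2-yn-1-one
Conditions: MnO2 (activated, 20 equiv), CH2Cl2, rt
Reagents that add atoms: none
Why: MnO2 oxidation is selective for the doubly activated benzylic and propargylic alcohol and leaves the alkene, the phenol and the silyl ethers untouched.

Step 19
Reactants: 28 1-(ring A aryl)-3-[3,4-bis(TBSO)phenyl]prop-2-yn-1-one
Product: 29 5,7-bis(TBSO)-2-[3,4-bis(TBSO)phenyl]-6-{[(1S,3S)-3-(TBSO)-6,6-dimethyl-2-methylidenecyclohexyl]methyl}-4H-chromen-4-one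
Conditions: DMAP (0.2 equiv), DMF, 30 °C
Reagents that add atoms: none
Why: In the amine-catalysed 6-endo-dig oxa-Michael cyclisation of an o-alkynoylphenol, DMAP adds to the ynone β-carbon and is displaced there by the phenol oxygen, which favours the flavone over the aurone, and because only the oxygen para to C7' is free, ring C closes to the 6-substituted and not the 8-substituted flavone.

Step 20
Reactants: 29 penta-O-TBS derivative of the target
Product: 30 target
Conditions: HF·pyridine (excess), pyridine, THF, 0 °C → rt, under argon; pH 7 phosphate buffer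
Reagents that add atoms: none
Why: Global fluoride desilylation driven by Si–F bond formation takes place in a pyridine-buffered medium too weakly acidic to protonate the exocyclic alkene (no chromane closure by the 5- or 7-hydroxyl) or to ionise the allylic alcohol, and not basic enough to let the catechol oxidise, so both stereocentres are kept.

Compound list
1 | ethyl levulinate | CCOC(=O)CCC(C)=O | starting material
2 | bromomagnesium alkoxide of ethyl 4-hydroxy-4-methylpentanoate | CCOC(=O)CCC(C)(C)O[Mg]Br | intermediate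
3 | 5,5-dimethyldihydrofuran-2(3H)-one | CC1(C)CCC(=O)O1 | intermediate
4 | ethynyltrimethylsilane | C#C[Si](C)(C)C | starting material
5 | lithium (trimethylsilyl)acetylide | [Li]C#C[Si](C)(C)C | intermediate
6 | 6-hydroxy-6-methyl-1-(trimethylsilyl)hept-1-yn-3-one | C[Si](C)(C)C#CC(=O)CCC(C)(C)O | intermediate
7 | (S)-6-methyl-1-(trimethylsilyl)hept-1-yne-3,6-diol | C[Si](C)(C)C#C[C@@H](O)CCC(C)(C)O | intermediate
8 | (S)-6-methylhept-1-yne-3,6-diol | C#C[C@@H](O)CCC(C)(C)O | intermediate
9 | (trimethylsilyl)methylmagnesium chloride | C[Si](C)(C)C[Mg]Cl | starting material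
10 | chelated (E)-alkenylmagnesium chloride, both hydroxyls as chloromagnesium alkoxides, Mg on C1' cis to C3' | C[Si](C)(C)C/C(=C/[Mg]Cl)[C@@H](O[Mg]Cl)CCC(C)(C)O[Mg]Cl | intermediate
11 | (1E,3S)-1-iodo-6-methyl-2-[(trimethylsilyl)methyl]hept-1-ene-3,6-diol | C[Si](C)(C)C/C(=C/I)[C@@H](O)CCC(C)(C)O | intermediate
12 | (5S,6E)-5-(TBSO)-7-iodo-2-methyl-6-[(trimethylsilyl)methyl]hept-6-en-2-ol | C[Si](C)(C)C/C(=C/I)[C@@H](O[Si](C)(C)C(C)(C)C)CCC(C)(C)O | intermediate
13 | 2,4,6-trihydroxybenzaldehyde | O=Cc1c(O)cc(O)cc1O | starting material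
14 | 4-formyl-3,5-dihydroxyphenyl pivalate | O=Cc1c(O)cc(OC(=O)C(C)(C)C)cc1O | intermediate
15 | 3,5-bis(TBSO)-4-formylphenyl pivalate | O=Cc1c(O[Si](C)(C)C(C)(C)C)cc(OC(=O)C(C)(C)C)cc1O[Si](C)(C)C(C)(C)C | intermediate
16 | 3,5-bis(TBSO)-4-(hydroxymethyl)phenyl pivalate | OCc1c(O[Si](C)(C)C(C)(C)C)cc(OC(=O)C(C)(C)C)cc1O[Si](C)(C)C(C)(C)C | intermediate
17 | 3,5-bis(TBSO)-4-(chloromethyl)phenyl pivalate | ClCc1c(O[Si](C)(C)C(C)(C)C)cc(OC(=O)C(C)(C)C)cc1O[Si](C)(C)C(C)(C)C | intermediate
18 | [2,6-bis(TBSO)-4-(pivaloyloxy)benzyl]zinc chloride | Cl[Zn]Cc1c(O[Si](C)(C)C(C)(C)C)cc(OC(=O)C(C)(C)C)cc1O[Si](C)(C)C(C)(C)C | intermediate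
19 | 4-[(2E,4S)-4-(TBSO)-7-hydroxy-7-methyl-3-(trimethylsilylmethyl)oct-2-en-1-yl]-3,5-bis(TBSO)phenyl pivalate | C[Si](C)(C)C/C(=C/Cc1c(O[Si](C)(C)C(C)(C)C)cc(OC(=O)C(C)(C)C)cc1O[Si](C)(C)C(C)(C)C)[C@@H](O[Si](C)(C)C(C)(C)C)CCC(C)(C)O | intermediate
20 | 4-{[(1S,3S)-3-(TBSO)-6,6-dimethyl-2-methylidenecyclohexyl]methyl}-3,5-bis(TBSO)phenyl pivalate | C=C1[C@@H](Cc2c(O[Si](C)(C)C(C)(C)C)cc(OC(=O)C(C)(C)C)cc2O[Si](C)(C)C(C)(C)C)C(C)(C)CC[C@@H]1O[Si](C)(C)C(C)(C)C | intermediate
21 | 4-{[(1S,3S)-3-(TBSO)-6,6-dimethyl-2-methylidenecyclohexyl]methyl}-3,5-bis(TBSO)phenol | C=C1[C@@H](Cc2c(O[Si](C)(C)C(C)(C)C)cc(O)cc2O[Si](C)(C)C(C)(C)C)C(C)(C)CC[C@@H]1O[Si](C)(C)C(C)(C)C | intermediate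
22 | 3-{[(1S,3S)-3-(TBSO)-6,6-dimethyl-2-methylidenecyclohexyl]methyl}-2,4-bis(TBSO)-6-hydroxybenzaldehyde | C=C1[C@@H](Cc2c(O[Si](C)(C)C(C)(C)C)cc(O)c(C=O)c2O[Si](C)(C)C(C)(C)C)C(C)(C)CC[C@@H]1O[Si](C)(C)C(C)(C)C | intermediate
23 | 3,4-dihydroxybenzaldehyde | O=Cc1ccc(O)c(O)c1 | starting material
24 | 3,4-bis(TBSO)benzaldehyde | O=Cc1ccc(O[Si](C)(C)C(C)(C)C)c(O[Si](C)(C)C(C)(C)C)c1 | intermediate
25 | 4-ethynyl-1,2-bis(TBSO)benzene | C#Cc1ccc(O[Si](C)(C)C(C)(C)C)c(O[Si](C)(C)C(C)(C)C)c1 | intermediate
26 | {[3,4-bis(TBSO)phenyl]ethynyl}magnesium bromide | Br[Mg]C#Cc1ccc(O[Si](C)(C)C(C)(C)C)c(O[Si](C)(C)C(C)(C)C)c1 | intermediate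
27 | benzylic propargylic alcohol, both carbinol epimers | C=C1[C@@H](Cc2c(O[Si](C)(C)C(C)(C)C)cc(O)c(C(O)C#Cc3ccc(O[Si](C)(C)C(C)(C)C)c(O[Si](C)(C)C(C)(C)C)c3)c2O[Si](C)(C)C(C)(C)C)C(C)(C)CC[C@@H]1O[Si](C)(C)C(C)(C)C | intermediate
28 | o-hydroxyaryl ynone | C=C1[C@@H](Cc2c(O[Si](C)(C)C(C)(C)C)cc(O)c(C(=O)C#Cc3ccc(O[Si](C)(C)C(C)(C)C)c(O[Si](C)(C)C(C)(C)C)c3)c2O[Si](C)(C)C(C)(C)C)C(C)(C)CC[C@@H]1O[Si](C)(C)C(C)(C)C | intermediate
29 | penta-O-TBS derivative of the target | C=C1[C@@H](Cc2c(O[Si](C)(C)C(C)(C)C)cc3oc(-c4ccc(O[Si](C)(C)C(C)(C)C)c(O[Si](C)(C)C(C)(C)C)c4)cc(=O)c3c2O[Si](C)(C)C(C)(C)C)C(C)(C)CC[C@@H]1O[Si](C)(C)C(C)(C)C | intermediate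
30 | target, (1'S,3'S) | C=C1[C@@H](Cc2c(O)cc3oc(-c4ccc(O)c(O)c4)cc(=O)c3c2O)C(C)(C)CC[C@@H]1O | target

Total step count: 20. Longest linear sequence: 14 steps (steps 1–6, 11–14 and 17–20).

**Steps most likely to fail**

**Step 12 (key cyclisation).**
- The C6' cation may be intercepted by the oxygen of the C3' silyl ether, which would close a five-membered ether with loss of the silyl group.
- The cation may lose a proton, and the acid released may protodesilylate the allylsilane.
- Ionisation may be too slow at temperatures that the silyl ethers survive.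
- Leakage through a boat would erode the trans selectivity.

The fallback sets out from 19 and comes back at 20, and it changes how the cation is made. Compound 19 is esterified with trifluoroacetic anhydride and pyridine in CH2Cl2 at 0 °C to the tertiary trifluoroacetate F1. This is used crude and ionised with MeAlCl2 in CH2Cl2 at −78 °C. The cation is then born from a carboxylate leaving group instead of a metal-bound hydroxyl, so no HCl is formed. Stray protons are destroyed as methane by the Al–CH3 bond. The aluminate counter-ion offers little free halide to strip silicon from a transient silyloxonium, so oxygen capture stays reversible while the C–C closure drains the equilibrium.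

**Step 14 (ortho-formylation).**
- Attack at a carbon wedged between the phenoxide and a bulky silyloxy group may be slow.
- Prolonged heating of magnesium phenoxides may lead to transfer of silyl groups between molecules.

The fallback sets out from 21 and comes back at 29, bypassing steps 14 and 17–19. Compound 21 is iodinated ortho to the free hydroxyl with N-iodosuccinimide (1.0 equiv, CH2Cl2, −40 °C) to the o-iodophenol F2. F2 and alkyne 25 are then joined by a carbonylative Sonogashira coupling with in-flask amine-promoted ring closure (PdCl2(PPh3)2, CO 1 atm, Et2NH, DMF, 50 °C). This passes through ynone 28 and gives 29 directly, so C4 comes from carbon monoxide instead of formaldehyde.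

**Step 5 (carbomagnesiation and iodinolysis).**
- Carbometalation of the doubly deprotonated diol may be sluggish.
- The terminal alkyne may be deprotonated instead.
- Iodine may attack the new allylsilane during the quench.

The fallback sets out from 8 and aldehyde 15 and comes back at 19, bypassing steps 5, 6 and 9–11. It makes the trisubstituted alkene by syn hydrometalation of an internal alkyne.
- Compound 8 is silylated at the secondary hydroxyl (TBSCl, imidazole, DMF) to the mono-TBS ether F3.
- Its dianion (n-BuLi, 2 equiv, THF, −78 °C) is added to 15 to give the benzylic propargylic alcohol F4.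
- Ionic hydrogenation (Et3SiH, CF3CO2H, CH2Cl2, −40 °C) removes the benzylic hydroxyl and gives the aryl-substituted internal alkyne F5.
- Syn hydrostannation (Bu3SnH, Pd(PPh3)4, THF, 0 °C → rt) places tin on C2', next to the oxygenated carbon, and gives the (E)-vinylstannane F6. The minor regioisomer is removed by chromatography.
- Iododestannylation (I2, CH2Cl2, 0 °C) gives the (E)-vinyl iodide F7.
- Negishi coupling of F7 with (trimethylsilyl)methylzinc chloride F8 (from 9 and ZnCl2; Pd(PPh3)4, THF, rt) gives 19. The zinc reagent is chosen over the Grignard reagent so that the pivalate survives.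

Further compounds
F1 | step 12 | tertiary trifluoroacetate of 19 | C[Si](C)(C)C/C(=C/Cc1c(O[Si](C)(C)C(C)(C)C)cc(OC(=O)C(C)(C)C)cc1O[Si](C)(C)C(C)(C)C)[C@@H](O[Si](C)(C)C(C)(C)C)CCC(C)(C)OC(=O)C(F)(F)F
F2 | step 14 | 4-{[(1S,3S)-3-(TBSO)-6,6-dimethyl-2-methylidenecyclohexyl]methyl}-3,5-bis(TBSO)-2-iodophenol | C=C1[C@@H](Cc2c(O[Si](C)(C)C(C)(C)C)cc(O)c(I)c2O[Si](C)(C)C(C)(C)C)C(C)(C)CC[C@@H]1O[Si](C)(C)C(C)(C)C
F3 | step 5 | (S)-5-(TBSO)-2-methylhept-6-yn-2-ol | C#C[C@@H](O[Si](C)(C)C(C)(C)C)CCC(C)(C)O
F4 | step 5 | 4-[(4S)-4-(TBSO)-1,7-dihydroxy-7-methyloct-2-yn-1-yl]-3,5-bis(TBSO)phenyl pivalate, both benzylic epimers | OC(C#C[C@@H](O[Si](C)(C)C(C)(C)C)CCC(C)(C)O)c1c(O[Si](C)(C)C(C)(C)C)cc(OC(=O)C(C)(C)C)cc1O[Si](C)(C)C(C)(C)C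
F5 | step 5 | 4-[(4S)-4-(TBSO)-7-hydroxy-7-methyloct-2-yn-1-yl]-3,5-bis(TBSO)phenyl pivalate | C(C#C[C@@H](O[Si](C)(C)C(C)(C)C)CCC(C)(C)O)c1c(O[Si](C)(C)C(C)(C)C)cc(OC(=O)C(C)(C)C)cc1O[Si](C)(C)C(C)(C)C
F6 | step 5 | 4-[(2E,4S)-4-(TBSO)-7-hydroxy-7-methyl-3-(tributylstannyl)oct-2-en-1-yl]-3,5-bis(TBSO)phenyl pivalate | CCCC[Sn](CCCC)(CCCC)/C(=C/Cc1c(O[Si](C)(C)C(C)(C)C)cc(OC(=O)C(C)(C)C)cc1O[Si](C)(C)C(C)(C)C)[C@@H](O[Si](C)(C)C(C)(C)C)CCC(C)(C)O
F7 | step 5 | 4-[(2E,4S)-4-(TBSO)-7-hydroxy-3-iodo-7-methyloct-2-en-1-yl]-3,5-bis(TBSO)phenyl pivalate | I/C(=C/Cc1c(O[Si](C)(C)C(C)(C)C)cc(OC(=O)C(C)(C)C)cc1O[Si](C)(C)C(C)(C)C)[C@@H](O[Si](C)(C)C(C)(C)C)CCC(C)(C)O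
F8 | step 5 | (trimethylsilyl)methylzinc chloride | C[Si](C)(C)C[Zn]Cl
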